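**Plan**
1. Retrosynthesis: both malonate ester C–O bonds are cut to give two molecules of (13E)-labd-13-ene-8α,15-diol. Each is cut at C13=C14 (olefination of a C13 methyl ketone) and at C8–C17 (methylenation of a C8 ketone; the 8α-hydroxyl returns by epoxidation and hydride opening).
2. The decalone is opened at C6–C7. C5 sits between the quaternary carbons C4 and C10 of ring A, so a C5=C6 exocyclic methylene can be attacked only at C6, and a radical at C7 beside the C8 carbonyl closes ring B 6-endo exactly there.
3. The open-chain iodomethyl ketone is cut at C7–C8 (chloromethyl addition to an ester), C9–C11 (enolate alkylation) and C9–C10 (decarboxylative allylation of 2,2,6-trimethylcyclohexanone; one allyl carbon is excised later).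
4. Forward: ring A is purchased, C10 is made quaternary, the C5 carbonyl becomes the methylene, the allyl group is trimmed to the C8 ester, the C11–C13/C16 chain and C7 are attached, and ring B is closed by the radical step. C17 with the 8-hydroxyl and C14–C15 follow, and the two halves are joined through malonyl dichloride last.
5. Stereochemistry: C10 from the palladium/phosphinooxazoline allylation; C5 from hydrogen-atom transfer anti to the C10 methyl; C9 by base equilibration; C8 by α-face epoxidation and hydride opening; 13E from the Horner–Wadsworth–Emmons step.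

Key step: step 12

Remark 1: labdane numbering is used (ring A = C1–C5, C10; ring B = C5–C10; C17 on C8; side chain C11–C16). The target is the (5S,8R,9R,10S,13E) diol esterified twice. The ring stereocentre set in step 2 is never touched again; its descriptor changes from R to S at step 12 only because the CIP priorities change.
Remark 2: (R)-t-Bu-PHOX is assumed to give the R ketone 5, by analogy with the parent 2-methylcyclohexanone system. Because the halves are joined last, 25 or 28 is to be recrystallised to enantiopurity before step 20, so that no diastereomeric diester forms.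

Step 1
Reactants: 1 2,2,6-trimethylcyclohexan-1-one; 2 allyl chloroformate
Product: 4 allyl 2,6,6-trimethylcyclohex-1-en-1-yl carbonate, via lithium enolate 3 (not isolated)
Conditions: LiN(SiMe3)2, THF, 0 °C; then 2, −78 °C
Reagents that add atoms: none
Why: The ketone has a single enolisable position, so the tetrasubstituted lithium enolate forms unambiguously and the hard chloroformate acylates it on oxygen (enol carbonate formation); no stereocentre is left.

Step 2
Reactants: 4 allyl 2,6,6-trimethylcyclohex-1-en-1-yl carbonate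
Product: 5 (2R)-2,6,6-trimethyl-2-(prop-2-en-1-yl)cyclohexan-1-one
Conditions: Pd2(dba)3 (2.5 mol %), (R)-t-Bu-PHOX [(R)-4-tert-butyl-2-(2-diphenylphosphanylphenyl)-4,5-dihydrooxazole, 6 mol %], THF, 25 °C
Reagents that add atoms: none
Why: Decarboxylative asymmetric Tsuji allylation: zerovalent palladium ionises the allyl carbonate, CO2 leaves, and the enolate and π-allyl fragment recombine inside the chiral phosphinooxazoline pocket, which selects one enolate face and sets the quaternary centre (R, the future C10).

Step 3
Reactants: 5 (2R)-2,6,6-trimethyl-2-(prop-2-en-1-yl)cyclohexan-1-one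
Product: 6 (2R)-1,2,6,6-tetramethyl-2-(prop-2-en-1-yl)cyclohexan-1-ol (both C1 epimers)
Conditions: MeLi, Et2O, 0 → 35 °C; then H2O
Reagents that add atoms: methyllithium, [Li]C
Why: 1,2-Addition of an organolithium to a ketone that cannot enolise, so hindrance only slows it; the new carbinol centre is not controlled because step 4 removes it.

Step 4
Reactants: 6 (2R)-1,2,6,6-tetramethyl-2-(prop-2-en-1-yl)cyclohexan-1-ol
Product: 8 (1R)-1,3,3-trimethyl-2-methylidene-1-(prop-2-en-1-yl)cyclohexane, via chlorosulfite ester 7 (not isolated)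
Conditions: SOCl2, pyridine, CH2Cl2, −20 → 0 °C
Reagents that add atoms: none
Why: Pyridine-mediated dehydration through the chlorosulfite (E2-type elimination): both ring neighbours of the carbinol carbon are quaternary, so only a methyl hydrogen can be lost and the exocyclic methylene is the only possible alkene, while the basic medium suppresses cationic methyl shifts.

Step 5
Reactants: 8 (1R)-1,3,3-trimethyl-2-methylidene-1-(prop-2-en-1-yl)cyclohexane
Product: 10 2-[(1R)-1,3,3-trimethyl-2-methylidenecyclohexyl]acetaldehyde, via vicinal diol 9 (not isolated)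
Conditions: OsO4 (2 mol %), NaIO4, 2,6-lutidine, dioxane/H2O 3:1, 20 °C
Reagents that add atoms: osmium tetroxide, O=[Os](=O)(=O)=O; sodium periodate, [Na+].[O-]I(=O)(=O)=O
Why: Lemieux–Johnson cleavage: osmylation is very sensitive to hindrance, so the monosubstituted allyl alkene is dihydroxylated and cleaved while the methylene wedged between two quaternary carbons should stay intact.

Step 6
Reactants: 10 2-[(1R)-1,3,3-trimethyl-2-methylidenecyclohexyl]acetaldehyde
Product: 11 2-[(1R)-1,3,3-trimethyl-2-methylidenecyclohexyl]acetic acid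
Conditions: NaClO2, NaH2PO4, 2-methyl-2-butene, t-BuOH/H2O, 0 → 20 °C
Reagents that add atoms: sodium chlorite, [Na+].[O-]Cl=O
Why: Pinnick oxidation of the aldehyde under buffered conditions; the excess scavenger alkene intercepts the hypochlorous acid before it can reach the hindered methylene.

Step 7
Reactants: 11 2-[(1R)-1,3,3-trimethyl-2-methylidenecyclohexyl]acetic acid
Product: 12 methyl 2-[(1R)-1,3,3-trimethyl-2-methylidenecyclohexyl]acetate
Conditions: MeI, K2CO3, DMF, 20 °C
Reagents that add atoms: iodomethane, CI
Why: Carboxylate O-alkylation (SN2) gives the ester without acid, which avoids acid-induced lactonisation onto the methylene.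

Step 8
Reactants: 13 2-(2-bromoethyl)-2-methyl-1,3-dioxolane
Product: 14 2-(2-iodoethyl)-2-methyl-1,3-dioxolane
Conditions: NaI, acetone, 56 °C
Reagents that add atoms: sodium iodide, [Na+].[I-]
Why: Finkelstein exchange, driven by precipitation of NaBr, gives the more reactive electrophile for the hindered enolate of step 9.

Step 9
Reactants: 12 methyl 2-[(1R)-1,3,3-trimethyl-2-methylidenecyclohexyl]acetate; 14 2-(2-iodoethyl)-2-methyl-1,3-dioxolane
Product: 16 methyl 4-(2-methyl-1,3-dioxolan-2-yl)-2-[(1R)-1,3,3-trimethyl-2-methylidenecyclohexyl]butanoate (both C2 epimers), via lithium ester enolate 15 (not isolated)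
Conditions: LiN(i-Pr)2, THF, −78 °C; then DMPU, 14, −78 → 0 °C
Reagents that add atoms: none
Why: Ester enolate alkylation (SN2) with a primary iodide forms C9–C11 at the only enolisable carbon; the new C9 centre is not controlled and both epimers are carried on, because C9 is equilibrated in step 13.

Step 10
Reactants: 16 methyl 4-(2-methyl-1,3-dioxolan-2-yl)-2-[(1R)-1,3,3-trimethyl-2-methylidenecyclohexyl]butanoate
Product: 18 1-chloro-5-(2-methyl-1,3-dioxolan-2-yl)-3-[(1R)-1,3,3-trimethyl-2-methylidenecyclohexyl]pentan-2-one (both C3 epimers), via tetrahedral lithium alkoxide 17 (not isolated)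
Conditions: ICH2Cl, MeLi·LiBr, THF, −78 °C; then AcOH, −78 °C
Reagents that add atoms: chloroiodomethane, ClCI
Why: Halomethyllithium acylation of an ester: chloromethyllithium, formed by iodine–lithium exchange in the presence of the ester, adds once to give an adduct that persists at −78 °C and collapses to the chloromethyl ketone only on the cold acidic quench, which excludes a second addition.

Step 11
Reactants: 18 1-chloro-5-(2-methyl-1,3-dioxolan-2-yl)-3-[(1R)-1,3,3-trimethyl-2-methylidenecyclohexyl]pentan-2-one
Product: 19 1-iodo-5-(2-methyl-1,3-dioxolan-2-yl)-3-[(1R)-1,3,3-trimethyl-2-methylidenecyclohexyl]pentan-2-one (both C3 epimers)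
Conditions: NaI, acetone, 20 °C, dark
Reagents that add atoms: sodium iodide, [Na+].[I-]
Why: Finkelstein exchange at the carbonyl-activated primary carbon gives the weak C–I bond needed for clean halogen abstraction by tin radicals.

Step 12
Reactants: 19 1-iodo-5-(2-methyl-1,3-dioxolan-2-yl)-3-[(1R)-1,3,3-trimethyl-2-methylidenecyclohexyl]pentan-2-one
Product: 20 (4aS,8aS)-5,5,8a-trimethyl-1-[2-(2-methyl-1,3-dioxolan-2-yl)ethyl]octahydronaphthalen-2(1H)-one (trans-fused; both C9 epimers, the 9β-epimer being 21)
Conditions: Bu3SnH (1.3 equiv) and AIBN (0.2 equiv) added over 8 h by syringe pump, PhH (5 mM), 80 °C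
Reagents that add atoms: none
Why: The tributyltin radical abstracts iodine from 19 to give the electrophilic primary C7 radical next to the C8 carbonyl, which adds to the terminal C6 of the exocyclic alkene and forms C6–C7; the resulting tertiary C5 radical takes hydrogen from Bu3SnH and carries the chain. The closest known reaction type is the tin hydride-mediated cyclisation of α-keto radicals that hold the carbonyl inside the forming ring onto 1,1-disubstituted alkenes, which closes endo. Ring B (C5–C6–C7–C8–C9–C10) closes in the 6-endo-trig mode, because the 5-exo alternative would bond C7 to C5 between the quaternary C4 and C10 and is further disfavoured by the strain the in-ring carbonyl puts on an exo transition state. The one new stereocentre, C5, is set when the C5 radical is quenched on the α face, opposite the axial C10 methyl and the axial 4β-methyl, which gives the trans ring fusion (5S). The step needs cyclisation to outrun direct reduction of the C7 radical, which is secured by slow Bu3SnH addition at high dilution and by the polarity match between the electrophilic radical and the electron-rich alkene. Both C9 epimers of 19 should cyclise, and C9 is corrected in step 13.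

Step 13
Reactants: 20 (4aS,8aS)-5,5,8a-trimethyl-1-[2-(2-methyl-1,3-dioxolan-2-yl)ethyl]octahydronaphthalen-2(1H)-one (C9 epimers)
Product: 21 (1R,4aS,8aS)-5,5,8a-trimethyl-1-[2-(2-methyl-1,3-dioxolan-2-yl)ethyl]octahydronaphthalen-2(1H)-one (14,15,17-trinorlabdane-8,13-dione 13-ethylene ketal)
Conditions: NaOMe (0.2 equiv), MeOH, 40 °C
Reagents that add atoms: none
Why: Enolate-mediated epimerisation α to the ketone moves the C9 side chain into the equatorial β position of the trans-decalone (9R, 9α-H), the thermodynamically preferred arrangement; C5 and C10 cannot enolise and are untouched.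

Step 14
Reactants: 21 (1R,4aS,8aS)-5,5,8a-trimethyl-1-[2-(2-methyl-1,3-dioxolan-2-yl)ethyl]octahydronaphthalen-2(1H)-one
Product: 22 2-methyl-2-{2-[(1S,4aS,8aS)-5,5,8a-trimethyl-2-methylidenedecahydronaphthalen-1-yl]ethyl}-1,3-dioxolane (14,15-dinorlabd-8(17)-en-13-one ethylene ketal)
Conditions: Ph3PCH3Br, KOt-Bu, toluene, 80 °C
Reagents that add atoms: methyltriphenylphosphonium bromide, C[P+](c1ccccc1)(c1ccccc1)c1ccccc1.[Br-]
Why: Wittig methylenation with the non-stabilised ylide turns the C8 carbonyl into the 8(17)-methylene; C9 already holds its preferred configuration, so the basic medium should not erode it (its descriptor becomes S by priority change only).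

Step 15
Reactants: 22 14,15-dinorlabd-8(17)-en-13-one ethylene ketal
Product: 23 8α,17-epoxy-14,15-dinorlabdan-13-one ethylene ketal (spiro-oxirane at C8, oxygen α, 8R)
Conditions: m-CPBA, NaHCO3, CH2Cl2, 0 °C
Reagents that add atoms: 3-chloroperoxybenzoic acid, OOC(=O)c1cccc(Cl)c1
Why: Prilezhaev epoxidation: the peracid approaches the exocyclic alkene from the α face because the β face is screened by the axial C10 methyl in a 1,3 relation to C8, which places the epoxide oxygen α and C17 β.

Step 16
Reactants: 23 8α,17-epoxy-14,15-dinorlabdan-13-one ethylene ketal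
Product: 24 (1R,2R,4aS,8aS)-2,5,5,8a-tetramethyl-1-[2-(2-methyl-1,3-dioxolan-2-yl)ethyl]decahydronaphthalen-2-ol (8α-hydroxy-14,15-dinorlabdan-13-one ethylene ketal)
Conditions: LiAlH4, THF, 0 → 65 °C; then H2O
Reagents that add atoms: none
Why: Hydride opening of the epoxide (SN2) at the primary C17 leaves the C8–O bond untouched, so the 8α-hydroxyl and the axial 8β-methyl arise with the configuration fixed in step 15; the ketal is inert to the hydride.

Step 17
Reactants: 24 8α-hydroxy-14,15-dinorlabdan-13-one ethylene ketal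
Product: 25 4-[(1R,2R,4aS,8aS)-2-hydroxy-2,5,5,8a-tetramethyldecahydronaphthalen-1-yl]butan-2-one (8α-hydroxy-14,15-dinorlabdan-13-one)
Conditions: 2 M aq HCl, THF, 20 °C
Reagents that add atoms: water, O
Why: Acid-catalysed ketal hydrolysis frees the C13 methyl ketone; dilute aqueous acid at room temperature should spare the tertiary 8-hydroxyl, and the water keeps the equilibrium on the open hydroxy ketone instead of the cyclic enol ether.

Step 18
Reactants: 25 8α-hydroxy-14,15-dinorlabdan-13-one
Product: 26 ethyl (2E)-5-[(1R,2R,4aS,8aS)-2-hydroxy-2,5,5,8a-tetramethyldecahydronaphthalen-1-yl]-3-methylpent-2-enoate (ethyl (13E)-8α-hydroxylabd-13-en-15-oate)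
Conditions: (EtO)2P(O)CH2CO2Et, NaH (excess), THF, 0 → 65 °C
Reagents that add atoms: triethyl phosphonoacetate, CCOC(=O)CP(=O)(OCC)OCC
Why: Horner–Wadsworth–Emmons olefination of the methyl ketone with the stabilised phosphonate anion forms C13=C14 with the ester trans to the larger C12 chain (13E) through reversible addition; the minor 13Z isomer is to be removed by chromatography, and the extra base covers the free tertiary alcohol.

Step 19
Reactants: 26 ethyl (13E)-8α-hydroxylabd-13-en-15-oate
Product: 28 (13E)-labd-13-ene-8α,15-diol, via enal 27 (not isolated)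
Conditions: i-Bu2AlH (4 equiv), CH2Cl2, −78 → 0 °C; then aq potassium sodium tartrate
Reagents that add atoms: none
Why: 1,2-Reduction of the α,β-unsaturated ester by the aluminium hydride passes through the enal to the allylic alcohol without touching the alkene geometry or the tertiary alcohol.

Step 20
Reactants: 28 (13E)-labd-13-ene-8α,15-diol (2 equiv); 29 malonyl dichloride (1 equiv)
Product: 31 bis[(13E)-8α-hydroxylabd-13-en-15-yl] malonate (CNP0254645.1), via malonyl monoester chloride 30 (not isolated)
Conditions: pyridine, CH2Cl2, 0 → 20 °C, slow addition of 29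
Reagents that add atoms: none
Why: Twofold nucleophilic acyl substitution at the diacid chloride by the primary allylic hydroxyl; the tertiary 8-hydroxyl, flanked by the axial C8 methyl and C9, is too hindered to be acylated under these conditions, so no protecting group is needed.

**Compound list**
1 | 2,2,6-trimethylcyclohexan-1-one (racemic) | CC1CCCC(C)(C)C1=O | starting material
2 | allyl chloroformate | C=CCOC(=O)Cl | starting material
3 | lithium 2,6,6-trimethylcyclohex-1-en-1-olate | [Li+].[O-]C1=C(C)CCCC1(C)C | intermediate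
4 | allyl 2,6,6-trimethylcyclohex-1-en-1-yl carbonate | C=CCOC(=O)OC1=C(C)CCCC1(C)C | intermediate
5 | (2R)-2,6,6-trimethyl-2-(prop-2-en-1-yl)cyclohexan-1-one | C=CC[C@@]1(C)CCCC(C)(C)C1=O | intermediate
6 | (2R)-1,2,6,6-tetramethyl-2-(prop-2-en-1-yl)cyclohexan-1-ol, both C1 epimers | C=CC[C@@]1(C)CCCC(C)(C)C1(C)O | intermediate
7 | chlorosulfite ester of 6 | C=CC[C@@]1(C)CCCC(C)(C)C1(C)OS(Cl)=O | intermediate
8 | (1R)-1,3,3-trimethyl-2-methylidene-1-(prop-2-en-1-yl)cyclohexane | C=CC[C@@]1(C)CCCC(C)(C)C1=C | intermediate
9 | 3-[(1R)-1,3,3-trimethyl-2-methylidenecyclohexyl]propane-1,2-diol, both C2 epimers | OCC(O)C[C@@]1(C)CCCC(C)(C)C1=C | intermediate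
10 | 2-[(1R)-1,3,3-trimethyl-2-methylidenecyclohexyl]acetaldehyde | O=CC[C@@]1(C)CCCC(C)(C)C1=C | intermediate
11 | 2-[(1R)-1,3,3-trimethyl-2-methylidenecyclohexyl]acetic acid | OC(=O)C[C@@]1(C)CCCC(C)(C)C1=C | intermediate
12 | methyl 2-[(1R)-1,3,3-trimethyl-2-methylidenecyclohexyl]acetate | COC(=O)C[C@@]1(C)CCCC(C)(C)C1=C | intermediate
13 | 2-(2-bromoethyl)-2-methyl-1,3-dioxolane | CC1(CCBr)OCCO1 | starting material
14 | 2-(2-iodoethyl)-2-methyl-1,3-dioxolane | CC1(CCI)OCCO1 | intermediate
15 | lithium enolate of 12 | [Li+].[O-]C(OC)=C[C@@]1(C)CCCC(C)(C)C1=C | intermediate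
16 | methyl 4-(2-methyl-1,3-dioxolan-2-yl)-2-[(1R)-1,3,3-trimethyl-2-methylidenecyclohexyl]butanoate, both C2 epimers | COC(=O)C(CCC1(C)OCCO1)[C@@]2(C)CCCC(C)(C)C2=C | intermediate
17 | lithium 1-chloro-2-methoxy-5-(2-methyl-1,3-dioxolan-2-yl)-3-[(1R)-1,3,3-trimethyl-2-methylidenecyclohexyl]pentan-2-olate | [Li+].[O-]C(CCl)(OC)C(CCC1(C)OCCO1)[C@@]2(C)CCCC(C)(C)C2=C | intermediate
18 | 1-chloro-5-(2-methyl-1,3-dioxolan-2-yl)-3-[(1R)-1,3,3-trimethyl-2-methylidenecyclohexyl]pentan-2-one, both C3 epimers | ClCC(=O)C(CCC1(C)OCCO1)[C@@]2(C)CCCC(C)(C)C2=C | intermediate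
19 | 1-iodo-5-(2-methyl-1,3-dioxolan-2-yl)-3-[(1R)-1,3,3-trimethyl-2-methylidenecyclohexyl]pentan-2-one, both C3 epimers | ICC(=O)C(CCC1(C)OCCO1)[C@@]2(C)CCCC(C)(C)C2=C | intermediate
20 | (4aS,8aS)-5,5,8a-trimethyl-1-[2-(2-methyl-1,3-dioxolan-2-yl)ethyl]octahydronaphthalen-2(1H)-one, trans-fused, both C9 epimers | CC1(CCC2[C@@]3(C)CCCC(C)(C)[C@@H]3CCC2=O)OCCO1 | intermediate
21 | (1R,4aS,8aS)-5,5,8a-trimethyl-1-[2-(2-methyl-1,3-dioxolan-2-yl)ethyl]octahydronaphthalen-2(1H)-one | CC1(CC[C@@H]2[C@@]3(C)CCCC(C)(C)[C@@H]3CCC2=O)OCCO1 | intermediate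
22 | 2-methyl-2-{2-[(1S,4aS,8aS)-5,5,8a-trimethyl-2-methylidenedecahydronaphthalen-1-yl]ethyl}-1,3-dioxolane | CC1(CC[C@@H]2[C@@]3(C)CCCC(C)(C)[C@@H]3CCC2=C)OCCO1 | intermediate
23 | 8α,17-epoxy-14,15-dinorlabdan-13-one ethylene ketal (8R spiro-oxirane, oxygen α) | CC1(CC[C@@H]2[C@@]3(C)CCCC(C)(C)[C@@H]3CC[C@@]24OC4)OCCO1 | intermediate
24 | (1R,2R,4aS,8aS)-2,5,5,8a-tetramethyl-1-[2-(2-methyl-1,3-dioxolan-2-yl)ethyl]decahydronaphthalen-2-ol | CC1(CC[C@@H]2[C@@]3(C)CCCC(C)(C)[C@@H]3CC[C@@]2(C)O)OCCO1 | intermediate
25 | 4-[(1R,2R,4aS,8aS)-2-hydroxy-2,5,5,8a-tetramethyldecahydronaphthalen-1-yl]butan-2-one | CC(=O)CC[C@@H]1[C@@]2(C)CCCC(C)(C)[C@@H]2CC[C@@]1(C)O | intermediate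
26 | ethyl (2E)-5-[(1R,2R,4aS,8aS)-2-hydroxy-2,5,5,8a-tetramethyldecahydronaphthalen-1-yl]-3-methylpent-2-enoate | CCOC(=O)/C=C(\C)CC[C@@H]1[C@@]2(C)CCCC(C)(C)[C@@H]2CC[C@@]1(C)O | intermediate
27 | (13E)-8α-hydroxylabd-13-en-15-al | O=C/C=C(\C)CC[C@@H]1[C@@]2(C)CCCC(C)(C)[C@@H]2CC[C@@]1(C)O | intermediate
28 | (13E)-labd-13-ene-8α,15-diol | OC/C=C(\C)CC[C@@H]1[C@@]2(C)CCCC(C)(C)[C@@H]2CC[C@@]1(C)O | intermediate
29 | malonyl dichloride | O=C(Cl)CC(=O)Cl | starting material
30 | (13E)-8α-hydroxylabd-13-en-15-yl 3-chloro-3-oxopropanoate | O=C(Cl)CC(=O)OC/C=C(\C)CC[C@@H]1[C@@]2(C)CCCC(C)(C)[C@@H]2CC[C@@]1(C)O | intermediate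
31 | bis[(13E)-8α-hydroxylabd-13-en-15-yl] malonate (CNP0254645.1) | C/C(=C\COC(=O)CC(=O)OC/C=C(\C)CC[C@@H]1[C@@]2(C)CCCC(C)(C)[C@@H]2CC[C@@]1(C)O)CC[C@@H]1[C@@]2(C)CCCC(C)(C)[C@@H]2CC[C@@]1(C)O | target

**Step count**
Total: 20 steps. Longest linear sequence: 19 steps (steps 1–7 and 9–20, from 1); step 8 is a one-step branch.

**Steps most likely to fail**

Step 12. The C7 radical may be reduced by the tin hydride before it cyclises, or the chain may stall at the very hindered C5 radical. The fallback removes the hydrogen donor from the cyclisation. It sets out from 18: displacement of chloride with KSC(S)OEt in acetone should give the S-(2-oxoalkyl) O-ethyl xanthate F1. Heating F1 with dilauroyl peroxide in 1,2-dichloroethane (degenerative xanthate group transfer) lets the same C7 radical add 6-endo to C6 over a long effective lifetime and caps C5 as the tertiary C5 xanthate F2. Bu3SnH/AIBN then removes the xanthate through the same C5 radical, with hydrogen delivered on the α face, and the route is rejoined at 20.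

Step 10. The carbenoid may deprotonate C9 or decompose before it adds to the hindered ester carbonyl. The fallback sets out from 16: reduction with i-Bu2AlH at −78 °C should give the aldehyde F3, a far better electrophile. Chloromethyllithium (ICH2Cl, MeLi·LiBr, −78 °C, cold quench) then adds to give the chlorohydrin F4, and Dess–Martin oxidation returns to the route at 18.

Step 9. E2 loss of HI from 14 under the basic, hindered enolate may outpace C-alkylation. The fallback replaces the alkylation by a conjugate addition and sets out from 12: LiN(i-Pr)2 and Me3SiCl give the trimethylsilyl ketene acetal F5. Mukaiyama–Michael addition of F5 to methyl vinyl ketone (TiCl4, CH2Cl2, −78 °C) should give the keto ester F6. Ketalisation with ethylene glycol (PPTS, benzene, water removal) then rejoins the route at 16.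

**Further compounds**
F1 | step 12 | O-ethyl S-{5-(2-methyl-1,3-dioxolan-2-yl)-2-oxo-3-[(1R)-1,3,3-trimethyl-2-methylidenecyclohexyl]pentyl} carbonodithioate | CCOC(=S)SCC(=O)C(CCC1(C)OCCO1)[C@@]2(C)CCCC(C)(C)C2=C
F2 | step 12 | C5 xanthate of decalone 20 (O-ethyl S-carbonodithioate at the ring-fusion carbon C5, C5 and C9 unassigned) | CC1(CCC2[C@@]3(C)CCCC(C)(C)C3(SC(=S)OCC)CCC2=O)OCCO1
F3 | step 10 | 4-(2-methyl-1,3-dioxolan-2-yl)-2-[(1R)-1,3,3-trimethyl-2-methylidenecyclohexyl]butanal | O=CC(CCC1(C)OCCO1)[C@@]2(C)CCCC(C)(C)C2=C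
F4 | step 10 | 1-chloro-5-(2-methyl-1,3-dioxolan-2-yl)-3-[(1R)-1,3,3-trimethyl-2-methylidenecyclohexyl]pentan-2-ol | ClCC(O)C(CCC1(C)OCCO1)[C@@]2(C)CCCC(C)(C)C2=C
F5 | step 9 | methyl trimethylsilyl ketene acetal of 12 | COC(O[Si](C)(C)C)=C[C@@]1(C)CCCC(C)(C)C1=C
F6 | step 9 | methyl 5-oxo-2-[(1R)-1,3,3-trimethyl-2-methylidenecyclohexyl]hexanoate | COC(=O)C(CCC(C)=O)[C@@]1(C)CCCC(C)(C)C1=C
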